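## Structural features

The target is an achiral 1H-isochromen-1-one (isocoumarin). Benzo ring A is fused to an α-pyranone that carries a pentyl chain at C3, with a free hydroxyl at C6 and an aryloxy group at C8. The C8 oxygen is bonded to C1' of ring B, a 2,4-dihydroxy-6-pentylphenyl unit. Ring B is therefore a pentylbenzene oxygenated at C1', C2' and C4', of which only the C1' oxygen is arylated. There is no stereocentre, so every problem is one of regiochemistry and reactivity. The ether is crowded on both sides: C1' has a substituent on each neighbour (hydroxyl at C2', pentyl at C6') and C8 lies peri to the lactone carbonyl C1. An aryl–aryl ether coupling would have to work at a doubly ortho-substituted centre and would also have to tell apart three oxygens of ring B and two of ring A. The fragile parts are the enol lactone (acyl bond O2–C1 and the C3=C4 bond; opened by hydroxide or alkoxide, reducible by hydrogenation) and the free resorcinol of ring B, which is sensitive to oxidants and to electrophilic halogen. The key step uses the fact that C1' is flanked by an oxygen-bearing carbon (C2') and by the pentyl-bearing carbon (C6'), with the second oxygen at C4'. That is the pattern left when a malonate carbon (C1') adds to the β-carbon of an enone (C6', whose carbonyl becomes C4') and the ketone methyl (C3') is then acylated by a malonate ester carbon (C2'). The ether oxygen can thus be attached to C1' while that carbon is still sp3 and unhindered.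

## Logic of the disconnections

15 to 14: the O–CH3 bond at C6 is added in thought. The C6 oxygen has to be masked from the second step onward, and a methyl ether is the one mask that tolerates amide base, selective Lewis-acid cleavage of its C8 twin, alkoxide, 140 °C and a quinone oxidant. Nothing is gained in skeleton, but one protecting group serves the whole route. The demand is a final boron tribromide cleavage that leaves the enol lactone and the diaryl ether untouched.

14 to 13: ring B is taken back to the dihydro level by adding two hydrogens, so that C2' and C4' become ketone carbons. A cyclohexane-1,3-dione is what a Michael–Claisen sequence delivers, and ring B becomes an aliphatic ring that can be assembled from open-chain pieces. The forward step must be a dehydrogenation that tolerates two electron-rich arenes. Loss of the aryloxy group is not a concern, because it sits alpha to the C2' carbonyl and its other neighbour, C6', carries no acidic hydrogen.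

13 to 12: a methoxycarbonyl group is put back on C1', which turns C1' into a malonate carbon. The forward step must remove an ester from a fully substituted carbon without hydroxide, so that the lactone stays closed. Halide attack on the ester methyl group meets that demand.

12 to 9 and 10: the bonds C1'–C6' and C2'–C3' are cut. C1'–C6' is a conjugate-addition bond (nucleophilic C1', β-carbon C6', carbonyl C4') and C2'–C3' is a Claisen bond (ketone methyl C3', ester carbonyl C2'). Ring B collapses to a nine-carbon enone and a malonate, and the crowded aryl–O–aryl bond becomes an aryl–O–alkyl bond. The forward step needs the malonate anion to add to the enone faster than it attacks the neighbouring lactone carbonyl, and it may use only one equivalent of a non-nucleophilic base.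

9 to 7 and 8: the O–C1' bond is cut. In the forward sense the C8 phenoxide displaces bromide from an activated, sterically small electrophile, so the hindered ether is formed at a non-aromatic carbon. The demands are O-alkylation in preference to bromine transfer, and a base mild enough to leave the acidic product alone.

7 to 6: an O–CH3 bond at C8 is added. Both phenols must be masked for the benzylic metalation and then told apart. The C8 methoxy group is peri to the C1 carbonyl and can be cleaved selectively by a chelating boron halide. The forward step must stop after one demethylation.

6 to 5: the lactone bond O2–C1 is cut, giving an open-chain keto ester. The closure must be run under acid. Under base the other enolate of the ketone could close onto the ester carbon and give a naphthalenediol.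

5 to 4 and 2: the C4–C3 bond (benzylic carbon to acyl carbon) is cut. The methyl group ortho to the ester is readily deprotonated, and C3 with its pentyl chain arrives as a six-carbon acyl donor. The forward step must stop at the ketone, which is why the acyl donor is 2 and not 1 itself.

4 to 3, and 2 to 1: two O–CH3 bonds and one amide C–N bond are cut, leading to the commercial compounds 3 and 1. Both forward steps are routine and place no special demand on the route.

## Other disconnections considered

Alternative 1: The cut goes through C4a–C4 and C8a–C1 and takes ring A, with the ether already in place, back to an aryne. In the forward sense CsF would unmask the 3-aryloxy-5-methoxybenzyne from 3-(2,4-dimethoxy-6-pentylphenoxy)-5-methoxy-2-(trimethylsilyl)phenyl trifluoromethanesulfonate A1. The aryne would insert into a carbon–carbonyl bond of dimethyl malonate A2 to give the homophthalate A3 (methyl 2-(2,4-dimethoxy-6-pentylphenoxy)-4-methoxy-6-(2-methoxy-2-oxoethyl)benzoate).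
- In its favour: one operation sets both carbon substituents of ring A in the correct ortho relation. The inductive effect of the aryloxy group should direct the malonate carbon to the remote aryne carbon, which places the acyl group next to the ether as required. Aryne insertion into malonates is an established reaction type, and its key C–C bond formation is probably at least the equal of a hindered conjugate addition in reliability.
- Against it: A1 must already contain the doubly ortho-substituted diaryl ether, so the central difficulty is moved and not solved. A1 itself needs a multistep preparation (ortho-silylation and triflation of a diaryl ether phenol). After A3 the pyranone with its pentyl chain still has to be built (acylation and decarboxylative closure of the homophthalate) and three methyl ethers removed.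
- Comparison: on step economy the chosen plan is expected to be shorter, and on structure it has the advantage that the ether is made at an sp3 carbon.

Alternative 2: The cut removes the C6–O and C4'–O bonds. In the forward sense 8-(2-methoxy-6-pentylphenoxy)-3-pentyl-1H-isochromen-1-one A4 would be borylated twice with [Ir(OMe)(cod)]2, 4,4'-di-tert-butyl-2,2'-bipyridine and bis(pinacolato)diboron, and NaBO3 oxidation in the same flask would give the diphenol A5 (6-hydroxy-8-(4-hydroxy-2-methoxy-6-pentylphenoxy)-3-pentyl-1H-isochromen-1-one).
- In its favour: C6 and C4' are the only aryl C–H positions with hydrogen on both neighbours, so steric control points to the correct sites. No oxygen on ring A needs protection, and no dehydrogenation is needed. On protecting-group economy and oxidation-state handling this alternative is better than the chosen plan. It is equal in ending with a single boron tribromide demethylation.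
- Against it: A4 again requires the crowded aryl–aryl ether to be made first. Two C–H functionalisations must both go to completion while C5, C7, C3' and C5' (the last two shielded only by methoxy or by one alkyl group) and the vinylic C4–H stay untouched, and partial or misplaced borylation would give phenols that are hard to separate. The basic perborate oxidation also meets the enol lactone.
- Comparison: mechanistically the selectivity rests on steric differences alone, whereas in the chosen plan the substitution pattern of ring B is fixed by the connectivity of the annulation.

Alternative 3: The cut removes C4a–C4 and O2–C3 and takes the pyranone off a benzoic acid. In the forward sense [Cp*RhCl2]2 (trivalent rhodium) with AgSbF6 would metalate 2-(2,4-dimethoxy-6-pentylphenoxy)-4-methoxybenzoic acid A6 at its only free ortho position. The hexanoyl sulfoxonium ylide A7 (dimethylsulfoxonium 2-oxoheptylide) would insert as a carbene, and condensation of the carboxyl oxygen with the ketone would close the ring to A8 (8-(2,4-dimethoxy-6-pentylphenoxy)-6-methoxy-3-pentyl-1H-isochromen-1-one). One global demethylation would then give the target.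
- In its favour: the plan is convergent, the regiochemistry is unambiguous because only one ortho C–H exists, the annulation is a known reaction type for benzoic acids, and only one step follows A8. From the diaryl ether onward it is clearly shorter than the chosen plan, and overall it is probably its equal or better in step count.
- Against it: A6 has to come from an Ullmann-type coupling between a 2-halobenzoic acid and a phenol substituted at both ortho positions, and that phenol needs its own regiocontrolled synthesis. The risk therefore sits in the very bond that the chosen plan makes by a simple displacement. A precious-metal catalyst and a silver salt are also needed.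
- Comparison: the chosen plan spends more steps to avoid the hindered coupling. Alternative 3 would be preferred if that coupling proved easy.

Key step: step 7

Remark on the chemistry: 11, 12 and 13 are racemic, and 12 and 13 are carried as mixtures of diastereomers because both sp3 centres become aromatic carbons in step 9. Compounds 1, 3, 8 and 10 are taken to be commercial. The methyl esters and the C6 methyl ether of 9 are kept on purpose: methyl esters are the least hindered for the conjugate addition and the best substrates for the dealkoxycarbonylation, and the C6 methoxy group, para to C8a, lowers the electrophilicity of the lactone carbonyl during the base step.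

## Route

Step 1
Reactants: 1 hexanoyl chloride
Product: 2 N-methoxy-N-methylhexanamide
Conditions: MeNH(OMe)·HCl (1.1 equiv), Et3N (2.2 equiv), CH2Cl2, 0 °C to rt
Reagents that add atoms: N,O-dimethylhydroxylamine hydrochloride, CNOC.Cl
Why: Acyl substitution of an acid chloride by the amine (Weinreb amide formation); the amide is needed because the acid chloride itself would over-react with the benzylic anion in step 3.

Step 2
Reactants: 3 methyl orsellinate (methyl 2,4-dihydroxy-6-methylbenzoate)
Product: 4 methyl 2,4-dimethoxy-6-methylbenzoate
Conditions: MeI (3 equiv), K2CO3 (3 equiv), acetone, reflux
Reagents that add atoms: iodomethane, CI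
Why: Williamson ether synthesis on both phenols; the hydrogen-bonded 2-hydroxyl reacts more slowly than the 4-hydroxyl, so excess reagent and heating are used to drive it to the diether.

Step 3
Reactants: 4 methyl 2,4-dimethoxy-6-methylbenzoate; 2 N-methoxy-N-methylhexanamide
Product: 5 methyl 2,4-dimethoxy-6-(2-oxoheptyl)benzoate
Conditions: LiN(iPr)2 (2.0 equiv), THF, −78 °C; 2 (1.1 equiv), −78 °C; AcOH, −78 °C
Reagents that add atoms: none
Why: Lateral (benzylic) lithiation of the ortho-toluate followed by Weinreb ketone synthesis; the chelated tetrahedral adduct prevents a second addition, the ester flanked by two ortho substituents resists self-condensation, and the cold acidic quench prevents closure of the ketone enolate onto the ester.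

Step 4
Reactants: 5 methyl 2,4-dimethoxy-6-(2-oxoheptyl)benzoate
Product: 6 6,8-dimethoxy-3-pentyl-1H-isochromen-1-one
Conditions: p-TsOH·H2O (0.2 equiv), toluene, reflux, 4 Å molecular sieves
Reagents that add atoms: none
Why: Acid-catalysed enol lactonisation: the conjugated benzylic enol attacks the protonated ester (6-exo-trig) and methanol is removed; acid is chosen because only oxygen of the enol can reach the ester, whereas base would allow carbon acylation to a naphthalenediol.

Step 5
Reactants: 6 6,8-dimethoxy-3-pentyl-1H-isochromen-1-one
Product: 7 8-hydroxy-6-methoxy-3-pentyl-1H-isochromen-1-one
Conditions: BCl3 (1.5 equiv), CH2Cl2, −78 °C to 0 °C; aq. NaHCO3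
Reagents that add atoms: none
Why: Chelation-controlled Lewis-acid demethylation: boron binds between the C1 carbonyl and the peri C8 methoxy oxygen, so chloride cleaves that methyl group only; the C6 methoxy group has no such assistance and the lactone is stable to BCl3 at this temperature.

Step 6
Reactants: 7 8-hydroxy-6-methoxy-3-pentyl-1H-isochromen-1-one; 8 dimethyl bromomalonate
Product: 9 dimethyl 2-[(6-methoxy-1-oxo-3-pentyl-1H-isochromen-8-yl)oxy]propanedioate
Conditions: 8 (1.1 equiv, slow addition), K2CO3 (1.5 equiv), acetone, 50 °C
Reagents that add atoms: none
Why: Williamson-type SN2 displacement of an activated secondary bromide by the phenoxide, the standard route to aryloxymalonates; the hindered ether oxygen is thus bonded to a small sp3 carbon, and the weak base with only a slight excess of 8 limits deprotonation and further reaction of the product.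

Step 7
Reactants: 9 dimethyl 2-[(6-methoxy-1-oxo-3-pentyl-1H-isochromen-8-yl)oxy]propanedioate; 10 (E)-non-3-en-2-one
Product: 12 methyl 1-[(6-methoxy-1-oxo-3-pentyl-1H-isochromen-8-yl)oxy]-2,4-dioxo-6-pentylcyclohexane-1-carboxylate (racemic mixture of diastereomers), via the open-chain Michael adduct 11 (not isolated)
Conditions: 10 (2 equiv), KOtBu (1.05 equiv, added last), THF/t-BuOH (5:1), −20 °C to 45 °C; 1 M HCl, 0 °C
Reagents that add atoms: none
Why: Deprotonation of 9 gives a doubly stabilised soft carbanion that adds 1,4 to the enone 10 (Michael addition), forming C1'–C6' and the ketone enolate of 11. Proton exchange through tert-butanol moves the enolate to the methyl carbon, which attacks one of the two equivalent ester carbonyls (Claisen condensation) to form C2'–C3'; loss of methoxide and deprotonation of the new 1,3-dione, the strongest acid present, make the sequence irreversible and use exactly one equivalent of base. The closest known reaction type is the malonate–enone Michael–Claisen annulation to 5-alkylcyclohexane-1,3-diones, here run with a malonate that already carries its third substituent. The ring closes in the 6-exo-trig mode, the enolate carbon attacking an ester carbonyl whose oxygen stays outside the ring; closure through the internal alpha carbon would give a four-membered ring and attack of the ketone on the lactone a nine-membered one, so ring size fixes the regiochemistry and places pentyl next to the ether carbon. Two stereocentres (C1 and C6 of the cyclohexane) form without control and none is needed, since both become aromatic carbons in step 9. The selectivity that matters is the chemoselectivity of the malonate anion: conjugate addition to 10 against attack on the peri lactone carbonyl C1, which would close a five-membered ring. This is secured by generating the anion in the presence of excess 10, by the donor oxygens at C6 and C8 that lower the electrophilicity of C1, and by the strain of bridging the peri positions; once C1' is quaternary that pathway no longer exists. With only one equivalent of hindered base no free alkoxide remains to open the enol lactone, because the charge ends on the dione enolate.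

Step 8
Reactants: 12 methyl 1-[(6-methoxy-1-oxo-3-pentyl-1H-isochromen-8-yl)oxy]-2,4-dioxo-6-pentylcyclohexane-1-carboxylate
Product: 13 8-[(2,4-dioxo-6-pentylcyclohexyl)oxy]-6-methoxy-3-pentyl-1H-isochromen-1-one (racemic mixture of diastereomers, largely enolised)
Conditions: LiCl (4 equiv), H2O (3 equiv), DMSO, 140 °C; dilute HCl work-up
Reagents that add atoms: none
Why: Krapcho dealkoxycarbonylation: chloride attacks the ester methyl group (SN2), and the β-keto carboxylate loses CO2 to give the dione enolate; no hydroxide or alkoxide is used, so the enol lactone and the aryl methyl ether are expected to survive.

Step 9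
Reactants: 13 8-[(2,4-dioxo-6-pentylcyclohexyl)oxy]-6-methoxy-3-pentyl-1H-isochromen-1-one
Product: 14 8-(2,4-dihydroxy-6-pentylphenoxy)-6-methoxy-3-pentyl-1H-isochromen-1-one
Conditions: DDQ (1.1 equiv), 1,4-dioxane, 80 °C
Reagents that add atoms: none
Why: Quinone dehydrogenation of a cyclohexane-1,3-dione to a resorcinol: hydride is taken from the tertiary C–H next to the aryloxy-substituted enol, proton loss and tautomerisation follow, and aromatisation is the driving force. The aryloxy group cannot leave because no carbanion can form beta to it, and the pentyl chain is meta to both new hydroxyls, so no quinone methide can form.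

Step 10
Reactants: 14 8-(2,4-dihydroxy-6-pentylphenoxy)-6-methoxy-3-pentyl-1H-isochromen-1-one
Product: 15 6-hydroxy-8-(2,4-dihydroxy-6-pentylphenoxy)-3-pentyl-1H-isochromen-1-one (target)
Conditions: BBr3 (5 equiv), CH2Cl2, −78 °C to rt; H2O, 0 °C
Reagents that add atoms: none
Why: Lewis-acid cleavage of the aryl methyl ether (bromide attack on the methyl group of the boron-complexed ether); the excess covers the two free phenols and the lactone carbonyl, and diaryl ethers and isocoumarins are stable to this reagent.

## Compound list

1 | hexanoyl chloride | CCCCCC(=O)Cl | starting material
2 | N-methoxy-N-methylhexanamide | CCCCCC(=O)N(C)OC | intermediate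
3 | methyl orsellinate (methyl 2,4-dihydroxy-6-methylbenzoate) | COC(=O)c1c(C)cc(O)cc1O | starting material
4 | methyl 2,4-dimethoxy-6-methylbenzoate | COC(=O)c1c(C)cc(OC)cc1OC | intermediate
5 | methyl 2,4-dimethoxy-6-(2-oxoheptyl)benzoate | COC(=O)c1c(CC(=O)CCCCC)cc(OC)cc1OC | intermediate
6 | 6,8-dimethoxy-3-pentyl-1H-isochromen-1-one | CCCCCc1cc2cc(OC)cc(OC)c2c(=O)o1 | intermediate
7 | 8-hydroxy-6-methoxy-3-pentyl-1H-isochromen-1-one | CCCCCc1cc2cc(OC)cc(O)c2c(=O)o1 | intermediate
8 | dimethyl bromomalonate (dimethyl 2-bromopropanedioate) | COC(=O)C(Br)C(=O)OC | starting material
9 | dimethyl 2-[(6-methoxy-1-oxo-3-pentyl-1H-isochromen-8-yl)oxy]propanedioate | COC(=O)C(Oc1cc(OC)cc2cc(CCCCC)oc(=O)c12)C(=O)OC | intermediate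
10 | (E)-non-3-en-2-one | CCCCC/C=C/C(C)=O | starting material
11 | dimethyl 2-[(6-methoxy-1-oxo-3-pentyl-1H-isochromen-8-yl)oxy]-2-(2-oxononan-4-yl)propanedioate (racemic; Michael adduct, not isolated) | COC(=O)C(Oc1cc(OC)cc2cc(CCCCC)oc(=O)c12)(C(=O)OC)C(CCCCC)CC(C)=O | intermediate
12 | methyl 1-[(6-methoxy-1-oxo-3-pentyl-1H-isochromen-8-yl)oxy]-2,4-dioxo-6-pentylcyclohexane-1-carboxylate (racemic mixture of diastereomers) | CCCCCC1CC(=O)CC(=O)C1(Oc1cc(OC)cc2cc(CCCCC)oc(=O)c12)C(=O)OC | intermediate
13 | 8-[(2,4-dioxo-6-pentylcyclohexyl)oxy]-6-methoxy-3-pentyl-1H-isochromen-1-one (racemic mixture of diastereomers) | CCCCCC1CC(=O)CC(=O)C1Oc1cc(OC)cc2cc(CCCCC)oc(=O)c12 | intermediate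
14 | 8-(2,4-dihydroxy-6-pentylphenoxy)-6-methoxy-3-pentyl-1H-isochromen-1-one | CCCCCc1cc2cc(OC)cc(Oc3c(O)cc(O)cc3CCCCC)c2c(=O)o1 | intermediate
15 | 6-hydroxy-8-(2,4-dihydroxy-6-pentylphenoxy)-3-pentyl-1H-isochromen-1-one (achiral) | CCCCCc1cc2cc(O)cc(Oc3c(O)cc(O)cc3CCCCC)c2c(=O)o1 | target

## Step count and least certain steps

Total step count: 10. Longest linear sequence: 9 (steps 2 to 10); step 1 is a one-step branch that joins at step 3.

Step 7 (key step).
- What may go wrong: the fully substituted malonate anion may attack the neighbouring lactone carbonyl (a five-membered, Dieckmann-type acyl transfer that expels the enol oxygen) instead of adding to the enone. The conjugate addition to a β-alkyl enone may also be slow and reversible for steric reasons, leaving the base free to consume the enone by self-condensation.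
- Fallback: a Lewis-acid route that never forms the free anion. It sets out from 9, which is converted with TMSOTf and Et3N in CH2Cl2 at 0 °C into the trimethylsilyl ketene acetal F1. Mukaiyama–Michael addition of F1 to 10 with TiCl4 in CH2Cl2 at −78 °C should give, after aqueous work-up, the neutral ketone 11. The fallback comes back to the route at 11, which is then closed to 12 with KOtBu as in step 7. With C1' already quaternary, attack on the lactone is no longer possible.

Step 9.
- What may go wrong: hydride abstraction from the hydrogen-bonded, electron-poor enol of the dione may be slow, and prolonged heating with the quinone may oxidise the electron-rich resorcinol product or the benzylic positions.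
- Fallback: activation as a dienol ether followed by a Saegusa–Ito oxidation. It sets out from 13, which is silylated twice with TMSOTf and Et3N in CH2Cl2 to the bis(trimethylsilyl) dienol ether F2. Pd(OAc)2 (divalent palladium, one equivalent) in MeCN at rt should palladate the aryloxy-bearing carbon, and β-hydride elimination and tautomerisation should give the mono-silylated resorcinol F3. Dilute HCl in the work-up removes the remaining silyl group, and the fallback comes back to the route at 14.

Step 6.
- What may go wrong: the C8 phenoxide is chelated to the lactone carbonyl and reacts slowly. Halophilic attack on bromine may then compete and brominate ring A, and carbonate may deprotonate the product, which can then be alkylated again or attack the lactone.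
- Fallback: a neutral carbenoid O–H insertion. Dimethyl 2-diazopropanedioate F4 is made from dimethyl malonate by diazo transfer (4-acetamidobenzenesulfonyl azide, Et3N, MeCN). The fallback sets out from 7, which is heated with F4 and catalytic Rh2(OAc)4 in toluene at 80 °C. Insertion of the rhodium carbenoid into the phenol O–H bond should give 9 directly, where the fallback comes back to the route.

Step 3.
- What may go wrong: the benzylic anion may be quenched by proton transfer from the alpha-CH2 of the amide, returning 4. If the mixture warms before the quench, the ketone enolate may close onto the ester carbon and give a naphthalenediol.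
- Fallback: the homophthalic acid route to 3-alkylisocoumarins. It sets out from 4, which is lithiated as before and carboxylated with CO2 to 2-[3,5-dimethoxy-2-(methoxycarbonyl)phenyl]acetic acid F5. Saponification (KOH, aqueous EtOH, reflux) gives 2-(carboxymethyl)-4,6-dimethoxybenzoic acid F6. Heating F6 with 1 at 200 °C (anhydride formation, C-acylation, decarboxylation, lactonisation) should give 6, where the fallback comes back to the route; steps 1, 3 and 4 are then not needed.

## Further compounds

F1 | step 7 | methyl 3-methoxy-2-[(6-methoxy-1-oxo-3-pentyl-1H-isochromen-8-yl)oxy]-3-[(trimethylsilyl)oxy]prop-2-enoate (silyl ketene acetal of 9, alkene geometry not fixed) | COC(=O)C(Oc1cc(OC)cc2cc(CCCCC)oc(=O)c12)=C(OC)O[Si](C)(C)C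
F2 | step 9 | 6-methoxy-3-pentyl-8-{[6-pentyl-2,4-bis(trimethylsilyloxy)cyclohexa-1,3-dien-1-yl]oxy}-1H-isochromen-1-one (racemic) | CCCCCC1CC(O[Si](C)(C)C)=CC(O[Si](C)(C)C)=C1Oc1cc(OC)cc2cc(CCCCC)oc(=O)c12
F3 | step 9 | 8-{2-hydroxy-6-pentyl-4-[(trimethylsilyl)oxy]phenoxy}-6-methoxy-3-pentyl-1H-isochromen-1-one | CCCCCc1cc2cc(OC)cc(Oc3c(O)cc(O[Si](C)(C)C)cc3CCCCC)c2c(=O)o1
F4 | step 6 | dimethyl 2-diazopropanedioate | COC(=O)C(=[N+]=[N-])C(=O)OC
F5 | step 3 | 2-[3,5-dimethoxy-2-(methoxycarbonyl)phenyl]acetic acid | COC(=O)c1c(CC(=O)O)cc(OC)cc1OC
F6 | step 3 | 2-(carboxymethyl)-4,6-dimethoxybenzoic acid | OC(=O)Cc1cc(OC)cc(OC)c1C(=O)O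
A1 | alternative 1 | 3-(2,4-dimethoxy-6-pentylphenoxy)-5-methoxy-2-(trimethylsilyl)phenyl trifluoromethanesulfonate | COc1cc(OS(=O)(=O)C(F)(F)F)c([Si](C)(C)C)c(Oc2c(OC)cc(OC)cc2CCCCC)c1
A2 | alternative 1 | dimethyl malonate | COC(=O)CC(=O)OC
A3 | alternative 1 | methyl 2-(2,4-dimethoxy-6-pentylphenoxy)-4-methoxy-6-(2-methoxy-2-oxoethyl)benzoate | COC(=O)Cc1cc(OC)cc(Oc2c(OC)cc(OC)cc2CCCCC)c1C(=O)OC
A4 | alternative 2 | 8-(2-methoxy-6-pentylphenoxy)-3-pentyl-1H-isochromen-1-one | CCCCCc1cc2cccc(Oc3c(OC)cccc3CCCCC)c2c(=O)o1
A5 | alternative 2 | 6-hydroxy-8-(4-hydroxy-2-methoxy-6-pentylphenoxy)-3-pentyl-1H-isochromen-1-one | CCCCCc1cc2cc(O)cc(Oc3c(OC)cc(O)cc3CCCCC)c2c(=O)o1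
A6 | alternative 3 | 2-(2,4-dimethoxy-6-pentylphenoxy)-4-methoxybenzoic acid | COc1ccc(C(=O)O)c(Oc2c(OC)cc(OC)cc2CCCCC)c1
A7 | alternative 3 | dimethylsulfoxonium 2-oxoheptylide (hexanoyl sulfoxonium ylide) | CCCCCC(=O)C=S(C)(C)=O
A8 | alternative 3 | 8-(2,4-dimethoxy-6-pentylphenoxy)-6-methoxy-3-pentyl-1H-isochromen-1-one | CCCCCc1cc2cc(OC)cc(Oc3c(OC)cc(OC)cc3CCCCC)c2c(=O)o1
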